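Readings and results are calculated on assumed constants, and the scatter is random.

Millimolar was the unit the meeting chose, so that charges could be subtracted from one another.

| setting | ash | elm | flask |
|---|---|---|---|
| substrate | 20 mM | 20 mM | 20 mM |
| coupling partner | 1.5 equiv | 1.5 equiv | 1.50 equiv |
| protic impurity | 5.6 mM | 8.8 mM | 4.00 mM |
| free catalyst | 0.097 mol% | 0.097 mol% | 0.097 mol% |
| second catalyst | 1 mol% | 1 mol% | 1 mol% |
| stray impurity | 80 µM | 80 µM | 80 µM |
| remark | run made earlier | run made earlier |  |
| time |  |  | 4.0 h |

- ash (time / h: intermediate / %, product / %): 0.0333: 14.8, 5.3; 0.0833: 21.2, 18.3; 0.200: 22.3, 47.5; 0.500: 12.3, 83.4; 1.33: 1.1, 100.2; 3.00: 0, 99.1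
- elm (time / h: intermediate / %, product / %): 0.0333: 14.0, 4.1; 0.0833: 22.0, 17.3; 0.200: 23.4, 46.0; 0.500: 14.9, 79.1; 1.33: 4.6, 95.7; 3.00: 1.0, 99.3

(each reading ± 0.5 percentage points)

- time up to 4.0 h at which intermediate stands highest
- the amount of intermediate, in percent of the substrate charged, at that time
- earliest time at which at least nineteen twentieths of that best amount are there
- latest time at which they still are

- what was read earlier has a scatter of 0.5 percentage points, one standard deviation

The analyst opened with the tails of the two runs. At 1.33 h, the ash run showed 1.1 % of intermediate and the elm run 4.6 %. Intermediate fell at 2.91 h⁻¹ in ash between 0.500 h and 1.33 h, and at 0.914 h⁻¹ in elm between 1.33 h and 3.00 h, slower. She warned that these are rough readings.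

The process chemist then proposed a balance. She assumed that each substrate and each protic impurity takes one coupling partner. The spare partner, 6.00 mM for the flask, is then the [coupling partner] charged less the [substrate] and [protic impurity] charged. Substrate is the limiting reagent in that balance. She argued that late in a run [coupling partner] approaches the spare partner, and that the rate of loss of intermediate follows it. Ash has 4.40 mM and elm 1.20 mM, a ratio of 3.67 against 3.18 in the readings. She committed to one figure: the flask ends with 20.0 % of its coupling partner.

Her balance offers no peak, so the meeting took that from the forecast: 22.6 % at 0.13 h, with the window asked for running from 0.087 h to 0.19 h. Its ground differs from hers: “the second catalyst appears to die in proportion to the protic impurity”.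

The flask peaks at 21.8 % at 0.130 h, and the window asked for runs from 0.0854 h to 0.194 h, a span of 6.52 min.

    substrate + free catalyst → free catalyst + intermediate (k = 85.4 L mol⁻¹ s⁻¹)
    coupling partner + second catalyst + intermediate → second catalyst + product (k = 1430 L² mol⁻² s⁻¹)
    coupling partner + protic impurity → quenched reagent (k = 0.133 L mol⁻¹ s⁻¹)
    second catalyst + stray impurity → spent catalyst (k = 660 L mol⁻¹ s⁻¹)

At 0.130 h, the best time, the flask holds 46.1 % substrate and 32.1 % product beside the intermediate. At 4.0 h, the flask keeps 20 % of its coupling partner. The neighbouring flask, charged with 6.00 equiv and otherwise the same, has a spare partner of 96.0 mM, which is 80.0 % of its charge. That neighbouring flask keeps 80 % of its coupling partner at 4.0 h.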